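## Structural features

The target 16 is a 3,4-dihydronaphthalen-1(2H)-one: ring B (C1 ketone, C2 and C3 methylenes, C4 methine) is fused through C4a and C8a to a hydroquinone ring A with hydroxyl groups at C5 and C8, the C8 hydroxyl lying peri to the C1 carbonyl. C4 is bonded to C1′ of a naphthalene that carries a free hydroxyl at C4′ and a methyl ether at C8′. The methoxy group therefore sits peri to the point of attachment and crowds the C4–C1′ bond from one side, while C5–OH and the C3 methylene crowd it from the other. C4 is the only stereocentre, (S) by the CIP rules (C4a > C1′ > C3 > H). It is a doubly benzylic methine with no stereogenic neighbour and no adjacent heteroatom or carbonyl group to steer its formation. The fragile elements are the hydroquinone (air oxidation to the quinone, above all in base), the electron-rich naphthol, the benzylic ketone, and the C4–H bond, whose loss by dehydrogenation or elimination would aromatise ring B. Three phenols must also be told apart from one aryl methyl ether. The real difficulty is the enantioselective construction of an isolated diarylmethine carbon whose two aryl groups are of similar size and both ortho-substituted. The key step exploits the fact that C4–C3–C2–C1 is a butanoate chain whose terminal carbon C4 bears both aryl carbons C4a and C1′: a but-3-enoate can take up ring A and the naphthalene one after the other on its CH2 terminus, after which C1 only has to be joined to C8a.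

## Logic of the disconnections

16 to 15: the three phenolic O–H groups are traced back to three O–CH2Ph bonds. One kind of protecting group on all three oxygens allows a single neutral, reductive release that leaves the aryl methyl ether alone, and it keeps the hydroquinone and the naphthol masked through every earlier step. There is no skeletal gain. The forward step must cleave three ethers, one of them hindered at C5, without reducing the C1 ketone.

15 to 13: the C1–C8a bond is cut. It joins an aryl ketone carbon to an alkoxy-activated arene position, the retron of a Friedel–Crafts acylation, and C8a is the only free carbon of ring A next to the chain. The tetralone becomes an open-chain 4,4-diarylbutanoic acid. The forward step, which passes through 14, must acylate ring A in preference to C2′ of the naphthalene and must be mild enough to keep the benzyl groups in place; C4 is not involved.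

13 to 12: the acyl C–O bond of the acid is traced back to a methyl ester. The ester is wanted in the metal-catalysed step, where a free carboxylate could capture the benzylic palladium intermediate as a lactone. The demand is only a hydrolysis that cannot reach the C4–H bond.

12 to 4, 10 and 11: both aryl bonds of C4 are cut, C4–C4a and C4–C1′, which leaves C4 as the CH2 terminus of 11. This is the largest simplification of the plan: every skeletal carbon and the stereocentre come from three small achiral pieces in one operation. The ortho-alkoxy ring is placed on the electrophilic partner 4 so that it enters first and stabilises the benzylic palladium intermediate. 4 is made as a dry, isolated salt for ion pairing, and 11 is used in excess. The forward step must put the first aryl group on the terminal carbon, bring palladium back to C4 and not toward the ester, couple there and not at C3, and distinguish the two faces of C4.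

4 to 3: the C–N2 unit is traced back to a C–NH2 group. The forward diazotisation must give a salt that can be isolated free of water and nucleophiles.

3 to 2: the amine is traced back to a nitro group. The reduction must spare two aryl benzyl ethers, which rules out hydrogenation over palladium.

2 to 1: the C–N bond is cut. All four free positions of the central ring of 1 are equivalent, so only mono-substitution has to be secured.

10 to 7: the C1′–B bond is cut back to a C–Br bond. The forward step, through 8 and 9, needs halogen–metal exchange faster than attack at the benzylic CH2, and a work-up that does not strip the boron from an electron-rich ring.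

7 to 6: the O–CH2Ph bond is cut. The benzyl group is put on after the halogen because the ether would make the two naphthalene rings nearly equal in reactivity.

6 to 5: the C–Br bond is cut. The free hydroxyl of 5 must direct the electrophile to the para α-carbon, which lies peri to the methoxy group, and not to C2 or to the other ring.

## Other disconnections considered

Alternative 1: The cut goes through C2–C3 of ring B and the C4–H bond. It leads back to the α-chloroketone A1, a ring A bis(methoxymethyl) ether with a chloroacetyl group on C8a and a 1-(naphthyl)ethenyl group on C4a. In the forward direction a flavin-dependent ene-reductase under visible light would transfer one electron to A1. The C2 radical left after loss of chloride would add to the alkene CH2 (6-endo-trig closure of ring B, giving a diaryl-stabilised radical at C4), and the flavin semiquinone would deliver a hydrogen atom to one face of C4 to give the tris(methoxymethyl) ether A2. Mild acid would then release 16.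
- In favour: ring B and the stereocentre arise in one operation, there is no Friedel–Crafts regiochemistry to settle, and only one step follows the key step against three in the chosen plan. On that count the alternative is the better. A protein pocket is also, in principle, the better tool for a hydrogen transfer to a prochiral radical.
- Against: A1 is a large, twisted, tri-ortho-substituted 1,1-diarylethene, well outside the substrate size such enzymes usually accept. The cyclised radical is hindered and strongly stabilised, hence a reluctant hydrogen-atom acceptor, so unselective quenching could erode the selectivity. A1 also needs a ring A with four contiguous substituents, which means a linear sequence clearly longer than the three-step branches of the chosen plan.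
- Comparison: structurally, the alternative forms the C4–aryl bonds early without stereochemistry and sets C4 last, while the chosen plan forms both bonds and the stereocentre together. Mechanistically, both key steps lie beyond established substrate scope, so neither has the advantage of precedent. The acetal groups of A2 would come off without hydrogen and metal, an equal or slightly better end game for a ketone-bearing product.

Alternative 2: The cut goes through C4–C4a and C1–C8a, the two bonds that join ring A to the carbon chain of ring B. It leads to the (E,E)-silyloxydiene A3 and 1,4-benzoquinone A4. Under a chiral Lewis acid A3 would add endo to A4 to give the all-cis cycloadduct A5, in which ring B is closed and the aryl-bearing carbon has the configuration of C4. Enolisation of the enedione would give ring A as the hydroquinone. Removal of the silyl group, transposition of the C1 oxygen to the ketone level with saturation of C2–C3, and debenzylation would complete 16.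
- In favour: the catalytic enantioselective Diels–Alder reaction of quinones is an established reaction type, so on precedent the alternative is the better. It closes ring B while forming both bonds to ring A, A4 is symmetric so no regiochemistry arises, and ring A needs no protecting groups.
- Against: three of the four stereocentres of A5 are made only to be erased. Once ring A is aromatic, the C1 silyloxy group and the C4 hydrogen stand 1,4 across a dihydronaphthalene, so elimination would aromatise ring B and delete C4; the doubly benzylic, allylic C4–H also invites double-bond migration. A4 is an oxidant that can dehydrogenate its own adduct, and the oxidation-level change at C1 has to be made next to a free hydroquinone. A3 must be prepared geometrically pure in several steps.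
- Comparison: the pericyclic step offers more reliable relative stereocontrol and firmer mechanistic ground. The chosen plan keeps C4 in a saturated chain where nothing can eliminate, and its longest line of seven steps is expected to be shorter than the nine or so needed here. In convergence the two are about equal.

Alternative 3: The cut goes through C4a–C5 and C8–C8a. The four carbons C5 to C8 of ring A are removed as the sulfonyl butenolide A7, and ring B remains as the enantioenriched 4-arylcyclohexenone A6, (4R) by the CIP rules but with the spatial arrangement of C4 in 16. With a hindered lithium alkoxide the anion of A7 would add to the β-carbon of A6, the resulting enolate would attack the lactone carbonyl, and loss of sulfinate with tautomerisation would give ring A directly as the hydroquinone in A8. Hydrogenolysis of the single benzyl ether would give 16.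
- In favour: the tetralone carbonyl and the free hydroquinone appear together, there is no Friedel–Crafts step, ring A needs no protecting groups, and only one step follows the key step. In protecting-group economy and in the end game the alternative is the better, and its annulation is a known reaction type for cyclic enones.
- Against: the stereocentre must be made first and then survive a strong base, although its hydrogen is the γ-hydrogen of the enone and both allylic and benzylic. Dienolate formation would racemise A6 and withdraw it from the conjugate addition. The nucleophile must attack the carbon directly next to the bulky, peri-substituted aryl group, and A6 needs its own asymmetric synthesis, which makes the route linear.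
- Comparison: structurally, the alternative separates the making of C4 from the assembly of the skeleton, while the chosen plan does both in one step from three fragments. Mechanistically, the anionic cascade is better precedented but less compatible with the stereocentre, whereas in the chosen route C4 never meets a base that can reach it. In step count the alternative is expected to be longer before its key step and shorter after it.

Key step: step 7

Assumption: the sense of induction of the chiral phosphate in step 7 cannot be predicted with confidence for this aryl pair; the acid is defined as the enantiomer that delivers the (4S) ester.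

## Route

Step 1
Reactants: 1 1,4-bis(benzyloxy)benzene
Product: 2 1,4-bis(benzyloxy)-2-nitrobenzene
Conditions: HNO3 (65%, 1.2 equiv), AcOH–CH2Cl2, 0 °C to rt
Reagents that add atoms: nitric acid, O[N+](=O)[O-]
Why: Electrophilic aromatic nitration; the dialkoxy ring is far more electron-rich than the benzyl phenyl rings, its four free positions are equivalent, and the first nitro group deactivates the ring against a second one.

Step 2
Reactants: 2 1,4-bis(benzyloxy)-2-nitrobenzene
Product: 3 2,5-bis(benzyloxy)aniline
Conditions: Fe powder (5 equiv), NH4Cl, EtOH–H2O (4:1), 80 °C
Reagents that add atoms: none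
Why: Béchamp-type reduction of the nitro group by electron transfer from iron; unlike hydrogenation over palladium it does not cleave aryl benzyl ethers.

Step 3
Reactants: 3 2,5-bis(benzyloxy)aniline
Product: 4 2,5-bis(benzyloxy)benzenediazonium tetrafluoroborate
Conditions: NaNO2 (1.05 equiv), HBF4 (48% aq, 3 equiv), MeCN–H2O, 0 °C; precipitation with cold Et2O, dried in vacuo in the dark
Reagents that add atoms: sodium nitrite, [Na+].[O-]N=O; tetrafluoroboric acid, [H+].F[B-](F)(F)F
Why: Diazotisation of a primary arylamine by nitrosation and dehydration; the non-nucleophilic tetrafluoroborate should give a crystalline salt that can be isolated dry, as the anion phase-transfer step requires, and the two alkoxy donors stabilise the cation.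

Step 4
Reactants: 5 5-methoxynaphthalen-1-ol
Product: 6 4-bromo-5-methoxynaphthalen-1-ol
Conditions: NBS (1.0 equiv), MeCN, −30 to 0 °C, dark
Reagents that add atoms: N-bromosuccinimide, O=C1CCC(=O)N1Br
Why: Electrophilic bromination directed by the free hydroxyl group, the strongest donor: the α-carbon C4 para to it should be preferred over the β-carbon C2 and over the methoxy ring, and acetonitrile favours para attack. The halogen is introduced before benzylation because the benzyl ether would make the two rings nearly equivalent.

Step 5
Reactants: 6 4-bromo-5-methoxynaphthalen-1-ol
Product: 7 1-(benzyloxy)-4-bromo-5-methoxynaphthalene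
Conditions: BnBr (1.1 equiv), K2CO3 (1.5 equiv), DMF, rt
Reagents that add atoms: benzyl bromide, BrCc1ccccc1
Why: Williamson ether synthesis on the naphthoxide; the oxygen is unhindered (peri to hydrogen) and should alkylate cleanly.

Step 6
Reactants: 7 1-(benzyloxy)-4-bromo-5-methoxynaphthalene
Product: 10 [4-(benzyloxy)-8-methoxynaphthalen-1-yl]boronic acid, via aryllithium 8 (not isolated), via lithium aryltrimethoxyborate 9 (not isolated)
Conditions: n-BuLi (1.05 equiv), THF, −78 °C; B(OMe)3 (2 equiv), −78 to 0 °C; 0.5 M aq HCl, 0 °C, brief
Reagents that add atoms: trimethyl borate, COB(OC)OC; water, O
Why: Bromine–lithium exchange at −78 °C is faster than deprotonation of the benzylic CH2 and gives an aryllithium held by the peri-methoxy oxygen; addition to the borate and brief hydrolysis should give the boronic acid.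

Step 7
Reactants: 4 2,5-bis(benzyloxy)benzenediazonium tetrafluoroborate; 11 methyl but-3-enoate; 10 [4-(benzyloxy)-8-methoxynaphthalen-1-yl]boronic acid
Product: 12 methyl (4S)-4-[2,5-bis(benzyloxy)phenyl]-4-[4-(benzyloxy)-8-methoxynaphthalen-1-yl]butanoate
Conditions: 4 (1.0 equiv), 11 (3 equiv), 10 (1.5 equiv), Pd2(dba)3 (5 mol%), 3,3′-bis(2,4,6-triisopropylphenyl)-1,1′-binaphthyl-2,2′-diyl hydrogen phosphate (12 mol%, the antipode that gives the (4S) ester 12), Na2CO3 (2 equiv), MTBE, 10 °C, dark
Reagents that add atoms: none
Why: Proposed new method: oxidative addition of 4 to zerovalent palladium gives a cationic aryl complex of divalent palladium that enters the ether phase as its ion pair with the chiral phosphate; insertion of 11 places C4a on the terminal alkene carbon (C4) and palladium on C3, β-hydride elimination toward C4 and reinsertion with the opposite regiochemistry return palladium to C4 as an η3-benzyl complex, and transmetalation from 10 followed by reductive elimination forms C4–C1′ and regenerates the catalyst; the closest known reaction type is the palladium-catalysed enantioselective 1,1-diarylation of acrylates with aryldiazonium salts and arylboronic acids under chiral anion phase transfer, from which this case differs by the extra methylene between alkene and ester. No ring is closed. The single new stereocentre C4 is controlled by the chiral phosphate, which as counter-anion or ligand of the cationic η3-benzyl palladium should select between the two diastereomeric complexes (interconverting by reversible β-hydride elimination and reinsertion) at the transmetalation and reductive elimination stage, where the naphthyl group is delivered with retention to the face that carries palladium. The step needs terminal regioselectivity in the insertion (secured by the unbiased monosubstituted alkene and the bulky ortho-substituted aryl group), 1,1- over 1,2-diarylation (secured by fast β-hydride elimination in a ligand-poor cationic complex and by the slow transmetalation of the peri-hindered 10), and migration toward the arene and not the ester (secured by the electron-rich ring A, whose ortho-benzyloxy group makes the η3-benzyl complex the thermodynamic sink, while a palladium enolate at C2 can revert). Direct biaryl coupling of 4 with 10 should be held back by the low concentration of dissolved diazonium ion, the excess of 11 and the hindrance of 10.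

Step 8
Reactants: 12 methyl (4S)-4-[2,5-bis(benzyloxy)phenyl]-4-[4-(benzyloxy)-8-methoxynaphthalen-1-yl]butanoate
Product: 13 (4S)-4-[2,5-bis(benzyloxy)phenyl]-4-[4-(benzyloxy)-8-methoxynaphthalen-1-yl]butanoic acid
Conditions: LiOH·H2O (3 equiv), THF–MeOH–H2O, rt; 1 M aq HCl to pH 3
Reagents that add atoms: lithium hydroxide, [Li+].[OH-]
Why: Saponification by acyl–oxygen cleavage; the C4–H bond of a diarylmethane is far too weakly acidic for hydroxide, so the configuration should be untouched.

Step 9
Reactants: 13 (4S)-4-[2,5-bis(benzyloxy)phenyl]-4-[4-(benzyloxy)-8-methoxynaphthalen-1-yl]butanoic acid
Product: 15 (4S)-5,8-bis(benzyloxy)-4-[4-(benzyloxy)-8-methoxynaphthalen-1-yl]-3,4-dihydronaphthalen-1(2H)-one, via mixed trifluoroacetic anhydride 14 (not isolated)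
Conditions: (CF3CO)2O (3 equiv), CH2Cl2 (0.02 M), 0 °C to rt
Reagents that add atoms: none
Why: Intramolecular Friedel–Crafts acylation through the mixed anhydride; C8a is the only free carbon of ring A next to the chain, lies ortho to a benzyloxy donor and closes a six-membered ring, whereas the competing naphthalene carbon C2′ is a β-position that neither alkoxy group activates directly. C4 is not involved and should keep its configuration.

Step 10
Reactants: 15 (4S)-5,8-bis(benzyloxy)-4-[4-(benzyloxy)-8-methoxynaphthalen-1-yl]-3,4-dihydronaphthalen-1(2H)-one
Product: 16 (4S)-5,8-dihydroxy-4-(4-hydroxy-8-methoxynaphthalen-1-yl)-3,4-dihydronaphthalen-1(2H)-one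
Conditions: H2 (1 atm), 10% Pd/C, EtOAc–THF, rt; filtration and concentration under argon
Reagents that add atoms: none
Why: Hydrogenolysis of the three aryl benzyl ethers in one operation; the aryl methyl ether is inert, and at one atmosphere in neutral solvent the conjugated, hydrogen-bonded C1 ketone and the diarylmethine C4–H are expected to survive.

## Compound list

1 | 1,4-bis(benzyloxy)benzene | c1ccc(COc2ccc(OCc3ccccc3)cc2)cc1 | starting material
2 | 1,4-bis(benzyloxy)-2-nitrobenzene | O=[N+]([O-])c1cc(OCc2ccccc2)ccc1OCc1ccccc1 | intermediate
3 | 2,5-bis(benzyloxy)aniline | Nc1cc(OCc2ccccc2)ccc1OCc1ccccc1 | intermediate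
4 | 2,5-bis(benzyloxy)benzenediazonium tetrafluoroborate | N#[N+]c1cc(OCc2ccccc2)ccc1OCc1ccccc1.F[B-](F)(F)F | intermediate
5 | 5-methoxynaphthalen-1-ol | COc1cccc2c(O)cccc12 | starting material
6 | 4-bromo-5-methoxynaphthalen-1-ol | COc1cccc2c(O)ccc(Br)c12 | intermediate
7 | 1-(benzyloxy)-4-bromo-5-methoxynaphthalene | COc1cccc2c(OCc3ccccc3)ccc(Br)c12 | intermediate
8 | [4-(benzyloxy)-8-methoxynaphthalen-1-yl]lithium | COc1cccc2c(OCc3ccccc3)ccc([Li])c12 | intermediate
9 | lithium [4-(benzyloxy)-8-methoxynaphthalen-1-yl]trimethoxyborate | COc1cccc2c(OCc3ccccc3)ccc([B-](OC)(OC)OC)c12.[Li+] | intermediate
10 | [4-(benzyloxy)-8-methoxynaphthalen-1-yl]boronic acid | COc1cccc2c(OCc3ccccc3)ccc(B(O)O)c12 | intermediate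
11 | methyl but-3-enoate | C=CCC(=O)OC | starting material
12 | methyl (4S)-4-[2,5-bis(benzyloxy)phenyl]-4-[4-(benzyloxy)-8-methoxynaphthalen-1-yl]butanoate | COc1cccc2c(OCc3ccccc3)ccc([C@@H](c3cc(OCc4ccccc4)ccc3OCc3ccccc3)CCC(=O)OC)c12 | intermediate
13 | (4S)-4-[2,5-bis(benzyloxy)phenyl]-4-[4-(benzyloxy)-8-methoxynaphthalen-1-yl]butanoic acid | COc1cccc2c(OCc3ccccc3)ccc([C@@H](c3cc(OCc4ccccc4)ccc3OCc3ccccc3)CCC(=O)O)c12 | intermediate
14 | (4S)-4-[2,5-bis(benzyloxy)phenyl]-4-[4-(benzyloxy)-8-methoxynaphthalen-1-yl]butanoic trifluoroacetic anhydride | COc1cccc2c(OCc3ccccc3)ccc([C@@H](c3cc(OCc4ccccc4)ccc3OCc3ccccc3)CCC(=O)OC(=O)C(F)(F)F)c12 | intermediate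
15 | (4S)-5,8-bis(benzyloxy)-4-[4-(benzyloxy)-8-methoxynaphthalen-1-yl]-3,4-dihydronaphthalen-1(2H)-one | COc1cccc2c(OCc3ccccc3)ccc([C@@H]3CCC(=O)c4c(OCc5ccccc5)ccc(OCc5ccccc5)c43)c12 | intermediate
16 | (4S)-5,8-dihydroxy-4-(4-hydroxy-8-methoxynaphthalen-1-yl)-3,4-dihydronaphthalen-1(2H)-one | COc1cccc2c(O)ccc([C@@H]3CCC(=O)c4c(O)ccc(O)c43)c12 | target

## Step count and least certain steps

Total steps: 10. Longest linear sequence: 7 (steps 1 to 3 or steps 4 to 6, then steps 7 to 10).

**Step 7 (key step, proposed new method).** The most likely failure is that the chain walk does not end at C4. The palladium hydride may leave the intermediate alkene, or palladium may migrate toward the ester and be protonated there, because transmetalation of the peri-hindered, electron-rich 10 may be too slow to capture the η3-benzyl complex. Direct biaryl coupling of 4 with 10, protodeboronation of 10 and cyclopalladation onto an ortho-benzyloxy group are further drains. Poor facial discrimination by the ion pair is possible because both aryl groups are ortho-substituted.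

Fallback by known chemistry, setting out from 4 and 10 and returning at 13:
- Heck–Matsuda arylation of methyl acrylate with 4 (Pd(OAc)2, MeOH, 40 °C) should give methyl (2E)-3-[2,5-bis(benzyloxy)phenyl]prop-2-enoate F1.
- Rhodium-catalysed asymmetric conjugate addition of 10 ([RhCl(C2H4)2]2, a chiral bicyclo[2.2.2]octadiene ligand of the enantiomeric series that leads to the (3S) product, aq KOH, dioxane, 50 °C) would set the stereocentre by carbometalation and give methyl (3S)-3-[2,5-bis(benzyloxy)phenyl]-3-[4-(benzyloxy)-8-methoxynaphthalen-1-yl]propanoate F2.
- Saponification with LiOH would give (3S)-3-[2,5-bis(benzyloxy)phenyl]-3-[4-(benzyloxy)-8-methoxynaphthalen-1-yl]propanoic acid F3.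
- Oxalyl chloride would give (3S)-3-[2,5-bis(benzyloxy)phenyl]-3-[4-(benzyloxy)-8-methoxynaphthalen-1-yl]propanoyl chloride F4.
- Trimethylsilyldiazomethane would give (4S)-4-[2,5-bis(benzyloxy)phenyl]-4-[4-(benzyloxy)-8-methoxynaphthalen-1-yl]-1-diazobutan-2-one F5.
- Wolff rearrangement in the presence of water (PhCO2Ag, Et3N, THF–H2O), the last stage of an Arndt–Eistert homologation, would add the missing carbon and deliver 13.

**Step 9.** Acid-promoted loss or migration of benzyl groups from the electron-rich rings, acylation of the naphthalene (at C2′ within the molecule or at C5′ between molecules), or sluggish ionisation of the mixed anhydride may compete. Fallback from 13, returning at 15: oxalyl chloride with catalytic DMF would give (4S)-4-[2,5-bis(benzyloxy)phenyl]-4-[4-(benzyloxy)-8-methoxynaphthalen-1-yl]butanoyl chloride F6. This would be cyclised without any added Brønsted or Lewis acid by dissolving it in 1,1,1,3,3,3-hexafluoropropan-2-ol at rt, where the solvent alone promotes ionisation of the acyl chloride. Loss of the C8 benzyl group at this stage would be harmless, since step 10 removes it anyway.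

**Step 6.** Deprotonation at the benzylic CH2 with rearrangement may compete with the exchange, and the boron may be lost from the electron-rich, peri-substituted ring during acidic work-up or storage. Fallback from 7, returning at 10: palladium-catalysed borylation with tetrahydroxydiboron (Pd(OAc)2, XPhos, KOAc, EtOH, 80 °C), which avoids both the organolithium and the acid; it makes no new compound (F0).

**Step 4.** Regiocontrol may be lost through attack at C2, attack on the methoxy ring at C8, or double bromination, because the position wanted is peri to the methoxy group. Fallback from 5, returning at 10, which fixes the position by oxidation instead of halogenation: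
- PhI(OAc)2 in MeCN–H2O should give 5-methoxynaphthalene-1,4-dione F7.
- Na2S2O4 would reduce it to 5-methoxynaphthalene-1,4-diol F8.
- One equivalent of benzyl bromide with K2CO3 under argon should alkylate the oxygen remote from the methoxy group (the other hydroxyl is hydrogen-bonded and hindered) to give 4-(benzyloxy)-8-methoxynaphthalen-1-ol F9.
- Tf2O and pyridine would give 4-(benzyloxy)-8-methoxynaphthalen-1-yl trifluoromethanesulfonate F10.
- The palladium-catalysed borylation with tetrahydroxydiboron described for step 6 would give 10.

**Step 10.** Over-reduction of the benzylic ketone, incomplete cleavage of the hindered C5 ether, or air oxidation of the hydroquinone during isolation may occur. Fallback from 15, returning at 16: BCl3 with pentamethylbenzene in CH2Cl2 at −78 °C. This is a Lewis-acid dealkylation with a cation scavenger, which should leave the ketone and, at this temperature, the methyl ether untouched; it makes no new compound (F0).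

## Further compounds

F1 | step 7 | methyl (2E)-3-[2,5-bis(benzyloxy)phenyl]prop-2-enoate | COC(=O)/C=C/c1cc(OCc2ccccc2)ccc1OCc1ccccc1
F2 | step 7 | methyl (3S)-3-[2,5-bis(benzyloxy)phenyl]-3-[4-(benzyloxy)-8-methoxynaphthalen-1-yl]propanoate | COc1cccc2c(OCc3ccccc3)ccc([C@@H](c3cc(OCc4ccccc4)ccc3OCc3ccccc3)CC(=O)OC)c12
F3 | step 7 | (3S)-3-[2,5-bis(benzyloxy)phenyl]-3-[4-(benzyloxy)-8-methoxynaphthalen-1-yl]propanoic acid | COc1cccc2c(OCc3ccccc3)ccc([C@@H](c3cc(OCc4ccccc4)ccc3OCc3ccccc3)CC(=O)O)c12
F4 | step 7 | (3S)-3-[2,5-bis(benzyloxy)phenyl]-3-[4-(benzyloxy)-8-methoxynaphthalen-1-yl]propanoyl chloride | COc1cccc2c(OCc3ccccc3)ccc([C@@H](c3cc(OCc4ccccc4)ccc3OCc3ccccc3)CC(=O)Cl)c12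
F5 | step 7 | (4S)-4-[2,5-bis(benzyloxy)phenyl]-4-[4-(benzyloxy)-8-methoxynaphthalen-1-yl]-1-diazobutan-2-one | COc1cccc2c(OCc3ccccc3)ccc([C@@H](c3cc(OCc4ccccc4)ccc3OCc3ccccc3)CC(=O)C=[N+]=[N-])c12
F6 | step 9 | (4S)-4-[2,5-bis(benzyloxy)phenyl]-4-[4-(benzyloxy)-8-methoxynaphthalen-1-yl]butanoyl chloride | COc1cccc2c(OCc3ccccc3)ccc([C@@H](c3cc(OCc4ccccc4)ccc3OCc3ccccc3)CCC(=O)Cl)c12
F0 | step 6 | none | none
F7 | step 4 | 5-methoxynaphthalene-1,4-dione | COc1cccc2C(=O)C=CC(=O)c12
F8 | step 4 | 5-methoxynaphthalene-1,4-diol | COc1cccc2c(O)ccc(O)c12
F9 | step 4 | 4-(benzyloxy)-8-methoxynaphthalen-1-ol | COc1cccc2c(OCc3ccccc3)ccc(O)c12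
F10 | step 4 | 4-(benzyloxy)-8-methoxynaphthalen-1-yl trifluoromethanesulfonate | COc1cccc2c(OCc3ccccc3)ccc(OS(=O)(=O)C(F)(F)F)c12
F0 | step 10 | none | none
A1 | alternative 1 | 2-chloro-1-{3,6-bis(methoxymethoxy)-2-[1-(8-methoxy-4-(methoxymethoxy)naphthalen-1-yl)ethenyl]phenyl}ethan-1-one | COc1cccc2c(OCOC)ccc(C(=C)c3c(OCOC)ccc(OCOC)c3C(=O)CCl)c12
A2 | alternative 1 | (4S)-5,8-bis(methoxymethoxy)-4-[8-methoxy-4-(methoxymethoxy)naphthalen-1-yl]-3,4-dihydronaphthalen-1(2H)-one | COc1cccc2c(OCOC)ccc([C@@H]3CCC(=O)c4c(OCOC)ccc(OCOC)c43)c12
A3 | alternative 2 | {[(1E,3E)-4-(4-(benzyloxy)-8-methoxynaphthalen-1-yl)buta-1,3-dien-1-yl]oxy}(tert-butyl)dimethylsilane | COc1cccc2c(OCc3ccccc3)ccc(/C=C/C=C/O[Si](C)(C)C(C)(C)C)c12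
A4 | alternative 2 | 1,4-benzoquinone | O=C1C=CC(=O)C=C1
A5 | alternative 2 | endo all-cis 5-[4-(benzyloxy)-8-methoxynaphthalen-1-yl]-8-(tert-butyldimethylsilyloxy)-4a,5,8,8a-tetrahydronaphthalene-1,4-dione, aryl carbon configured as C4 of 16 | COc1cccc2c(OCc3ccccc3)ccc([C@@H]3C=C[C@H](O[Si](C)(C)C(C)(C)C)[C@@H]4C(=O)C=CC(=O)[C@H]34)c12
A6 | alternative 3 | (4R)-4-[4-(benzyloxy)-8-methoxynaphthalen-1-yl]cyclohex-2-en-1-one | COc1cccc2c(OCc3ccccc3)ccc([C@@H]3CCC(=O)C=C3)c12
A7 | alternative 3 | 5-(benzenesulfonyl)furan-2(5H)-one | O=C1C=CC(O1)S(=O)(=O)c1ccccc1
A8 | alternative 3 | (4S)-4-[4-(benzyloxy)-8-methoxynaphthalen-1-yl]-5,8-dihydroxy-3,4-dihydronaphthalen-1(2H)-one | COc1cccc2c(OCc3ccccc3)ccc([C@@H]3CCC(=O)c4c(O)ccc(O)c43)c12
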